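The monomer in chains a flask like these yields depends on how much free monomer each living end takes in before it becomes dead end A, so that is what I reckon with. Here are the flasks, the earlier runs and the questions.

| flask | free monomer | initiator | remark | time |
|---|---|---|---|---|
| alder | 0.22 M | 1.7 mM | run made earlier |  |
| ash | 0.22 M | 6.8 mM | run made earlier |  |
| alpha | 0.22 M | 11 mM |  | 50 min |
| beta | 0.22 M | 3.0 mM |  | 150 min |

| run | time / min | monomer in chains / % | free monomer / % |
|---|---|---|---|
| alder | 2.00 | 3 | 99 |
| alder | 5.00 | 3 | 99 |
| alder | 10.0 | 4 | 97 |
| alder | 15.0 | 9 | 94 |
| alder | 20.0 | 9 | 94 |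
| alder | 30.0 | 9 | 90 |
| alder | 40.0 | 11 | 86 |
| ash | 5.00 | 9 | 94 |
| ash | 10.0 | 14 | 86 |
| ash | 15.0 | 20 | 79 |
| ash | 20.0 | 25 | 73 |
| ash | 25.0 | 33 | 69 |
| ash | 30.0 | 37 | 64 |
| ash | 40.0 | 42 | 60 |

(standard deviation of a reading: 1.5 percentage points)

- which of the two ends with the higher amount of monomer in chains, in percent of the free monomer charged ("neither" if they lie within 2 percentage points) (alpha / beta / neither)
- monomer in chains at the end, in percent of the free monomer charged, alpha
- monomer in chains at the end, in percent of the free monomer charged, beta

Take conversion as the mean of the monomer in chains and the free monomer gone, and use its logarithm, ln(1/(1 − conversion)), as the measure of growth.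

In the first instants I assume that each initiator becomes one living end within minutes. The readings do not speak against this: at 20.0 min, the log conversion read in ash is 3.86 times that of alder, for a charge 4.00 times as large.

In the middle of ash, conversion stands at 14.0% at 10.0 min, 26.0% at 20.0 min, 36.5% at 30.0 min and 41.0% at 40.0 min. Log conversion gains 0.301 over the first stretch and 0.227 over the next equal one. So I read the living ends of ash as falling to 75.2% in 20.0 min, which means a lifetime of 70.3 min. Between 10.0 min and 30.0 min, ash used 49.5 mM of free monomer and, by this reading, lost 1.46 mM of living ends. That gives a reading of 33.9, the chain budget: free monomer taken in per living end lost, the kinetic chain length.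

For the end, the budget of beta covers 46.2% of the free monomer charged, which makes initiator its limiting reagent. After 2.13 lifetimes, I expect 40.7%. The budget of alpha covers 169%, so there I scale the ash rate to 0.0281 min⁻¹ and count 0.711 lifetimes, which gives 63.4%, ahead of beta.

The forecast chose alpha, with 55% (46% to 64%) for alpha and 50% (40% to 60%) for beta, judging that “Alpha is ahead, but only modestly”; my figures are higher for alpha and lower for beta.

The flask gives alpha as the higher, with 65.6% for alpha and 40.2% for beta.

    living end + free monomer → dead end A (k = 0.00120 L mol⁻¹ s⁻¹)
    2 initiator → spent initiator B (k = 0.00180 L mol⁻¹ s⁻¹)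
    free monomer + living end → monomer in chains + living end, rate k3*[living end]*[free monomer] (k = 0.0420 L mol⁻¹ s⁻¹)
    free monomer + initiator → living end + monomer in chains (k = 0.0370 L mol⁻¹ s⁻¹)

In beta, 40.2% in chains means 2.61 mM of living ends lost at the chain budget, which by this reckoning leaves 0.390 mM of living ends from the 3.0 mM of initiator charged; at 150 min beta holds 0.559 mM. The neighbouring flask is beta left until 6.0 h. That is 5.12 lifetimes, enough to spend nearly all of the budget, so the reckoning gives 45.9%. That flask reads 47.6% in chains, with 51% of its free monomer still unbound.

The earlier runs and the new flask are simulated for substances that don't exist.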